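**Assumption:** the target has no stereocentre and no stereogenic double bond, so there is no configuration to set; acid 2 is taken as a catalogue compound.

**Retrosynthetic overview**
1. Ring C is closed last through its two C–O bonds: O1–C8a from a ring A C–H ortho to the carbonyl (borylation, then oxidation) and O1–C2 by addition–elimination with loss of HNMe2, leading back to enaminone 4.
2. Enaminone 4 comes from deoxybenzoin 3 and DMF-DMA (C2–C3 bond).
3. Deoxybenzoin 3 comes from Friedel–Crafts acylation of veratrole 1 (ring A) with arylacetic acid 2 (ring B).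
4. Rings A and B are bought; only ring C is built.

**Step 1**
Reactants: 1 1,2-dimethoxybenzene (veratrole); 2 2-(2,3,4-trimethoxyphenyl)acetic acid
Product: 3 1-(3,4-dimethoxyphenyl)-2-(2,3,4-trimethoxyphenyl)ethan-1-one
Conditions: PPA, 1 (3 equiv), 70 °C, 3 h
Reagents that add atoms: none
Why: Friedel–Crafts acylation; PPA activates 2 as its acylium ion, which attacks veratrole para to a methoxy group (the only unhindered activated site), excess 1 suppresses self-acylation of ring B, and the aryl methyl ethers are stable in PPA at this temperature.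

**Step 2**
Reactants: 3 1-(3,4-dimethoxyphenyl)-2-(2,3,4-trimethoxyphenyl)ethan-1-one
Product: 4 (E)-3-(dimethylamino)-1-(3,4-dimethoxyphenyl)-2-(2,3,4-trimethoxyphenyl)prop-2-en-1-one
Conditions: DMF-DMA (3 equiv), PhMe, 105 °C, 12 h; crystallise
Reagents that add atoms: N,N-dimethylformamide dimethyl acetal, COC(OC)N(C)C
Why: Aminomethylenation of an active methylene with an amide acetal (enaminone formation); the CH2 between carbonyl and aryl condenses with loss of two MeOH, the push–pull alkene settles as the E isomer (its geometry does not matter later), and no stereocentre is formed.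

**Step 3**
Reactants: 4 (E)-3-(dimethylamino)-1-(3,4-dimethoxyphenyl)-2-(2,3,4-trimethoxyphenyl)prop-2-en-1-one
Product: 7 6,7,2',3',4'-pentamethoxyisoflavone, via ortho-boryl enaminone 5 (not isolated), via ortho-hydroxy enaminone 6 (not isolated)
Conditions: [Ir(OMe)(cod)]2 (2.5 mol%), P[3,5-(CF3)2C6H3]3 (10 mol%), B2pin2 (1.1 equiv), methylcyclohexane–CPME, 90 °C; then NaBO3·4H2O (1.5 equiv), THF–H2O, rt; then AcOH, 50 °C
Reagents that add atoms: sodium perborate tetrahydrate NaBO3·4H2O (supplies O1; anion drawn as the peroxoborate dimer, water of crystallisation omitted), [Na+].[Na+].O[B-]1(O)OO[B-](O)(O)OO1; bis(pinacolato)diboron (its boron is carried only by intermediate 5, none remains in 7), CC1(C)OB(OC1(C)C)B1OC(C)(C)C(C)(C)O1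
Why: Proposed new method: carbonyl-directed iridium-catalysed ortho C–H borylation with a push–pull enaminone as the directing group, telescoped to ring closure; the vinylogous-amide oxygen (more Lewis basic than the ester and ketone oxygens known to direct) binds the phosphine-ligated trivalent iridium tris(boryl) complex at its open site, so C–H cleavage goes through a five-membered O,C-iridacycle at ring A C6 (C2 is blocked by the flanking OMe, ring B would need a six-membered chelate, the aminomethylene C–H is geminal to NMe2 and more crowded, and 4 has no enolisable α-H); perborate then turns C–B into C–O by 1,2-aryl shift from boron to oxygen, and AcOH lets the phenol add to the aminomethylene carbon and expel HNMe2 (addition–elimination) to close ring C; the closest known reactions are ester-, amide- and ketone-directed iridium ortho-borylation, one-pot borylation–oxidation of arenes to phenols and the cyclisation of 2-hydroxyaryl enaminones to chromones; no stereocentre is formed.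

**Compound list**
1 | 1,2-dimethoxybenzene (veratrole) | COc1ccccc1OC | starting material
2 | 2-(2,3,4-trimethoxyphenyl)acetic acid | COc1ccc(CC(=O)O)c(OC)c1OC | starting material
3 | 1-(3,4-dimethoxyphenyl)-2-(2,3,4-trimethoxyphenyl)ethan-1-one | COc1ccc(cc1OC)C(=O)Cc1ccc(OC)c(OC)c1OC | intermediate
4 | (E)-3-(dimethylamino)-1-(3,4-dimethoxyphenyl)-2-(2,3,4-trimethoxyphenyl)prop-2-en-1-one | CN(C)/C=C(\c1ccc(OC)c(OC)c1OC)C(=O)c1ccc(OC)c(OC)c1 | intermediate
5 | (E)-3-(dimethylamino)-1-[4,5-dimethoxy-2-(4,4,5,5-tetramethyl-1,3,2-dioxaborolan-2-yl)phenyl]-2-(2,3,4-trimethoxyphenyl)prop-2-en-1-one | CN(C)/C=C(\c1ccc(OC)c(OC)c1OC)C(=O)c1cc(OC)c(OC)cc1B1OC(C)(C)C(C)(C)O1 | intermediate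
6 | (E)-3-(dimethylamino)-1-(2-hydroxy-4,5-dimethoxyphenyl)-2-(2,3,4-trimethoxyphenyl)prop-2-en-1-one | CN(C)/C=C(\c1ccc(OC)c(OC)c1OC)C(=O)c1cc(OC)c(OC)cc1O | intermediate
7 | 6,7-dimethoxy-3-(2,3,4-trimethoxyphenyl)-4H-chromen-4-one (6,7,2',3',4'-pentamethoxyisoflavone) | COc1cc2occ(-c3ccc(OC)c(OC)c3OC)c(=O)c2cc1OC | target

**Total step count:** 3. **Longest linear sequence:** 3 steps (1 + 2 → 3 → 4 → 7).

**Steps most likely to fail**

Step 3 (the new step). The risks are borylation at the aminomethylene C–H (cis to the carbonyl in E-4) instead of ring A, catalyst inhibition by the strongly binding vinylogous amide, and low conversion. The fallback uses known chemistry, sets out from 2 and comes back at 6. Acid 2 is condensed with 3,4-dimethoxyphenol F1 in neat BF3·OEt2 at 85 °C; C-acylation occurs ortho to the hydroxyl and para to the 3-OMe and gives 1-(2-hydroxy-4,5-dimethoxyphenyl)-2-(2,3,4-trimethoxyphenyl)ethan-1-one F2. Heating F2 with DMF-DMA in PhMe at 100 °C gives ortho-hydroxy enaminone 6, which closes to 7 with AcOH as in step 3.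

Step 1. The risks are self-acylation of the electron-rich ring B of 2 and acid-induced lactonisation through its ortho methoxy group. The fallback sets out from 1 and comes back at 3. Veratrole 1 is acetylated (AcCl, AlCl3, CH2Cl2, 0 °C) to 1-(3,4-dimethoxyphenyl)ethan-1-one F3, which is also a cheap catalogue compound. F3 then undergoes α-arylation with 1-bromo-2,3,4-trimethoxybenzene F4 (Pd2(dba)3 as the zerovalent palladium source, XPhos, NaOtBu, PhMe, 80 °C) to give 3.

Step 2. The risk is slow or incomplete condensation at the CH2, which is hindered by the ortho-methoxy aryl group. The fallback sets out from 3 and comes back at 4. Claisen formylation of 3 (HCO2Et, NaH, THF, 0 °C to rt) gives (Z)-3-hydroxy-1-(3,4-dimethoxyphenyl)-2-(2,3,4-trimethoxyphenyl)prop-2-en-1-one F5. Condensation of F5 with Me2NH (2 M in THF, cat. AcOH, rt) gives 4.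

**Further compounds**
F1 | step 3 | 3,4-dimethoxyphenol | COc1ccc(O)cc1OC
F2 | step 3 | 1-(2-hydroxy-4,5-dimethoxyphenyl)-2-(2,3,4-trimethoxyphenyl)ethan-1-one | COc1ccc(CC(=O)c2cc(OC)c(OC)cc2O)c(OC)c1OC
F3 | step 1 | 1-(3,4-dimethoxyphenyl)ethan-1-one | CC(=O)c1ccc(OC)c(OC)c1
F4 | step 1 | 1-bromo-2,3,4-trimethoxybenzene | COc1ccc(Br)c(OC)c1OC
F5 | step 2 | (Z)-3-hydroxy-1-(3,4-dimethoxyphenyl)-2-(2,3,4-trimethoxyphenyl)prop-2-en-1-one | O/C=C(/c1ccc(OC)c(OC)c1OC)C(=O)c1ccc(OC)c(OC)c1
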